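**Strategy.** The cyclodecadiene is closed at C2–C3 by reading the (Z)-homoallylic alcohol C2(OH)–C3H2–C4(Me)=C5 of the ten-membered ring, together with the oxygen on C6, as the product of a double allylboration. The precursor is the trans-α-methylene-γ-butyrolactone carrying at C6 an anti secondary allylboronate [C5(Bpin)–C4(Me)=C3H2] and, on C7, the C8 angelate chain ending in a C2 allylic alcohol. Oxidation to the enal triggers an intramolecular allylboration that, in one operation, forms C2–C3, closes the carbocycle, transfers chirality from C5 to C2 and creates the cis C4=C5 alkene. C7 and C8 come from an indium Barbier union steered by a glyceraldehyde-derived, traceless dioxolane.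

Key step: step 14

Remark (numbering): carbon atoms of all intermediates carry the germacrane numbers of the target (C1=C10, C4=C5, lactone C6–O–C12(=O)–C11(=C13H2)–C7, angelate on C8, C14 on C10, C15 on C4).

Remark (assumption): in step 8 the aldehyde is taken to attack C7 anti to the dioxolane C–O bond in the conformer of minimal allylic 1,3-strain, and in step 13 (R)-TRIP is taken to direct attack to the Re face of the aldehyde as with simple aldehydes; if either sense is reversed, the antipodal acetonide or catalyst is used with no other change.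

**Route**

Step 1
Reactants: 1 but-2-yne-1,4-diol
Product: 2 4-[(tert-butyldiphenylsilyl)oxy]but-2-yn-1-ol
Conditions: TBDPSCl (0.3 equiv), imidazole, DMF, 0 °C to rt
Reagents that add atoms: tert-butyl(chloro)diphenylsilane, CC(C)(C)[Si](Cl)(c1ccccc1)c1ccccc1
Why: Silylation of one hydroxyl of the symmetric diol, used in excess, gives the mono-ether (silyl ether formation) and differentiates C14–O from C2–O.

Step 2
Reactants: 2 4-[(tert-butyldiphenylsilyl)oxy]but-2-yn-1-ol
Product: 4 (Z)-4-[(tert-butyldiphenylsilyl)oxy]-3-iodobut-2-en-1-ol, via alkenylalanate 3 (not isolated)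
Conditions: NaAlH2(OCH2CH2OMe)2, THF, 0 °C to rt; EtOAc; then I2, −78 to 0 °C
Reagents that add atoms: iodine, II
Why: Hydroxyl-directed anti-hydroalumination of the propargylic alcohol followed by iododealumination places iodine on C10 cis to the C2 hydroxymethyl group, which fixes the C1=C10 geometry (C2 cis to the future C9) for the rest of the route.

Step 3
Reactants: 4 (Z)-4-[(tert-butyldiphenylsilyl)oxy]-3-iodobut-2-en-1-ol
Product: 5 (Z)-tert-butyl{[2-iodo-4-(triethylsilyloxy)but-2-en-1-yl]oxy}diphenylsilane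
Conditions: Et3SiCl, imidazole, CH2Cl2, 0 °C
Reagents that add atoms: chlorotriethylsilane, CC[Si](Cl)(CC)CC
Why: Silyl ether formation masks the C2 hydroxyl as a triethylsilyl ether that is more acid-labile than the tert-butyldiphenylsilyl ether and is removed in step 10.

Step 4
Reactants: 5 (Z)-tert-butyl{[2-iodo-4-(triethylsilyloxy)but-2-en-1-yl]oxy}diphenylsilane; 6 oxirane
Product: 8 (E)-3-{[(tert-butyldiphenylsilyl)oxy]methyl}-5-[(triethylsilyl)oxy]pent-3-en-1-ol, via alkenyl Grignard 7 (not isolated)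
Conditions: iPrMgCl·LiCl, THF, −40 °C; then CuI (10 mol %), 6, −40 to 0 °C; aq. NH4Cl
Reagents that add atoms: none
Why: Iodine–magnesium exchange occurs with retention of the alkene geometry and the copper-catalysed ring opening of the epoxide by the alkenyl Grignard reagent attaches C9 and C8.

Step 5
Reactants: 8 (E)-3-{[(tert-butyldiphenylsilyl)oxy]methyl}-5-[(triethylsilyl)oxy]pent-3-en-1-ol
Product: 9 (E)-3-{[(tert-butyldiphenylsilyl)oxy]methyl}-5-[(triethylsilyl)oxy]pent-3-enal
Conditions: Dess–Martin periodinane, NaHCO3, CH2Cl2, 0 °C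
Reagents that add atoms: none
Why: Buffered Dess–Martin oxidation should give the β,γ-unsaturated aldehyde without shift of the alkene into conjugation; the aldehyde is used at once.

Step 6
Reactants: 10 (R)-2,2-dimethyl-1,3-dioxolane-4-carbaldehyde; 11 methyl acrylate
Product: 12 methyl 2-{[(4R)-2,2-dimethyl-1,3-dioxolan-4-yl](hydroxy)methyl}prop-2-enoate (both carbinol epimers)
Conditions: DABCO, 1,4-dioxane/H2O, rt
Reagents that add atoms: none
Why: Morita–Baylis–Hillman reaction; the carbinol centre formed is erased in step 7, so both epimers are carried on.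

Step 7
Reactants: 12 methyl 2-{[(4R)-2,2-dimethyl-1,3-dioxolan-4-yl](hydroxy)methyl}prop-2-enoate
Product: 13 methyl (Z)-2-(bromomethyl)-3-[(4S)-2,2-dimethyl-1,3-dioxolan-4-yl]prop-2-enoate
Conditions: NBS, Me2S, CH2Cl2, 0 °C to rt
Reagents that add atoms: N-bromosuccinimide, BrN1C(=O)CCC1=O
Why: Bromination with allylic transposition (bromosulfonium activation, SN2′) should give the (Z)-2-(bromomethyl)enoate, the isomer with the vinylic hydrogen cis to the ester.

Step 8
Reactants: 9 (E)-3-{[(tert-butyldiphenylsilyl)oxy]methyl}-5-[(triethylsilyl)oxy]pent-3-enal; 13 methyl (Z)-2-(bromomethyl)-3-[(4S)-2,2-dimethyl-1,3-dioxolan-4-yl]prop-2-enoate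
Product: 15 methyl (3R,4R,6E)-6-{[(tert-butyldiphenylsilyl)oxy]methyl}-3-[(4S)-2,2-dimethyl-1,3-dioxolan-4-yl]-4-hydroxy-2-methylidene-8-[(triethylsilyl)oxy]oct-6-enoate, via allylindium 14 (not isolated)
Conditions: In powder, THF/H2O (3:1), 0 °C to rt
Reagents that add atoms: none
Why: Indium-mediated Barbier allylation through a closed six-membered transition state: the (Z)-allylindium gives the syn C7/C8 pair, and the dioxolane centre, with its C–H eclipsing the alkene to minimise allylic 1,3-strain, directs the aldehyde to the C7 face anti to its C–O bond, so that C7 and C8 should arise with the configuration of the target.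

Step 9
Reactants: 15 methyl (3R,4R,6E)-6-{[(tert-butyldiphenylsilyl)oxy]methyl}-3-[(4S)-2,2-dimethyl-1,3-dioxolan-4-yl]-4-hydroxy-2-methylidene-8-[(triethylsilyl)oxy]oct-6-enoate; 16 angelic acid
Product: 18 methyl (3R,4R,6E)-6-{[(tert-butyldiphenylsilyl)oxy]methyl}-3-[(4S)-2,2-dimethyl-1,3-dioxolan-4-yl]-2-methylidene-4-{[(2Z)-2-methylbut-2-enoyl]oxy}-8-[(triethylsilyl)oxy]oct-6-enoate, via mixed anhydride 17 (not isolated)
Conditions: 16, 2,4,6-Cl3C6H2COCl, Et3N, toluene, rt; then 15, toluene, 75 °C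
Reagents that add atoms: none
Why: Yamaguchi esterification through the mixed anhydride, run without a nucleophilic catalyst, should acylate C8–OH with retention at C8 and without isomerisation of the angelate to the tiglate.

Step 10
Reactants: 18 methyl (3R,4R,6E)-6-{[(tert-butyldiphenylsilyl)oxy]methyl}-3-[(4S)-2,2-dimethyl-1,3-dioxolan-4-yl]-2-methylidene-4-{[(2Z)-2-methylbut-2-enoyl]oxy}-8-[(triethylsilyl)oxy]oct-6-enoate
Product: 19 methyl (3R,4R,6E)-6-{[(tert-butyldiphenylsilyl)oxy]methyl}-3-formyl-8-hydroxy-2-methylidene-4-{[(2Z)-2-methylbut-2-enoyl]oxy}oct-6-enoate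
Conditions: H5IO6, EtOAc, 0 °C to rt; used crude
Reagents that add atoms: none
Why: Periodic acid hydrolyses the terminal acetonide and cleaves the resulting glycol to the C6 aldehyde (glycol cleavage), so the dioxolane acts as a traceless chiral formyl equivalent, and the acidic medium removes the triethylsilyl ether.

Step 11
Reactants: 20 prop-2-yn-1-ol
Product: 22 (E)-2-methyl-3-(4,4,5,5-tetramethyl-1,3,2-dioxaborolan-2-yl)prop-2-en-1-ol, via alkenylalane 21 (not isolated)
Conditions: Me3Al, Cp2ZrCl2 (20 mol %), CH2Cl2, 0 °C to rt; then iPrOBpin, −78 °C to rt; aq. work-up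
Reagents that add atoms: trimethylaluminium, C[Al](C)C; 2-isopropoxy-4,4,5,5-tetramethyl-1,3,2-dioxaborolane, CC(C)OB1OC(C)(C)C(C)(C)O1
Why: Zirconium-catalysed syn-carboalumination (Negishi) adds methyl and aluminium cis across the alkyne, and transmetalation from aluminium to boron gives the (E)-alkenylboronate with C15 in place.

Step 12
Reactants: 22 (E)-2-methyl-3-(4,4,5,5-tetramethyl-1,3,2-dioxaborolan-2-yl)prop-2-en-1-ol
Product: 23 2,2'-[(1E)-2-methylprop-1-ene-1,3-diyl]bis(4,4,5,5-tetramethyl-1,3,2-dioxaborolane)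
Conditions: B2pin2, Pd(MeCN)4(BF4)2 (5 mol %), DMSO/MeOH, 50 °C
Reagents that add atoms: bis(pinacolato)diboron, CC1(C)OB(OC1(C)C)B1OC(C)(C)C(C)(C)O1
Why: Palladium-catalysed borylation of the allylic alcohol through a π-allyl intermediate should deliver boron to the unsubstituted terminus with retention of the (E)-geometry and give the 1,3-diboryl reagent.

Step 13
Reactants: 19 methyl (3R,4R,6E)-6-{[(tert-butyldiphenylsilyl)oxy]methyl}-3-formyl-8-hydroxy-2-methylidene-4-{[(2Z)-2-methylbut-2-enoyl]oxy}oct-6-enoate; 23 2,2'-[(1E)-2-methylprop-1-ene-1,3-diyl]bis(4,4,5,5-tetramethyl-1,3,2-dioxaborolane)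
Product: 26 (1R,3E)-3-{[(tert-butyldiphenylsilyl)oxy]methyl}-5-hydroxy-1-{(2R,3R)-4-methylidene-2-[(1R)-2-methyl-1-(4,4,5,5-tetramethyl-1,3,2-dioxaborolan-2-yl)prop-2-en-1-yl]-5-oxooxolan-3-yl}pent-3-en-1-yl (2Z)-2-methylbut-2-enoate, via borate 24 (not isolated), via hydroxy ester 25 (not isolated)
Conditions: (R)-TRIP [(R)-3,3'-bis(2,4,6-triisopropylphenyl)-1,1'-binaphthyl-2,2'-diyl hydrogen phosphate] (5 mol %), 4 Å MS, toluene, −30 °C to rt; then SiO2, CH2Cl2, rt
Reagents that add atoms: none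
Why: Brønsted-acid-catalysed allylboration, the first stage of a double allylboration: the chair transition state of the (E)-γ-boryl allylboronate gives the anti C5/C6 pair, catalyst control reinforced by the Felkin–Anh preference should set (6R) and hence (5R), and the C6 hydroxyl set free on work-up lactonises onto the methyl ester to the trans-lactone.

Step 14
Reactants: 26 (1R,3E)-3-{[(tert-butyldiphenylsilyl)oxy]methyl}-5-hydroxy-1-{(2R,3R)-4-methylidene-2-[(1R)-2-methyl-1-(4,4,5,5-tetramethyl-1,3,2-dioxaborolan-2-yl)prop-2-en-1-yl]-5-oxooxolan-3-yl}pent-3-en-1-yl (2Z)-2-methylbut-2-enoate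
Product: 29 (2S,6R,7R,8R)-8-angeloyloxy-14-[(tert-butyldiphenylsilyl)oxy]-2-hydroxygermacra-1(10)E,4Z,11(13)-trien-6,12-olide, via enal 27 (not isolated), via borate ester 28 (not isolated)
Conditions: Dess–Martin periodinane, NaHCO3, CH2Cl2, 0 °C; then dilution to 0.002 M, 35 °C; N(CH2CH2OH)3, H2O
Reagents that add atoms: none
Why: Proposed new method: Dess–Martin oxidation unmasks the C2 enal 27, whose oxygen binds the boron on C5 while C2 accepts C3 of the allylboronate through a six-membered chair transition state with allyl transposition, so that the C2–C3 bond, the C4=C5 alkene and the carbocycle form together before hydrolysis of borate ester 28. The closest known reactions are the intermolecular second stage of double allylborations of anti-β-oxy α-substituted allylboronates and intramolecular allylborations that close five- to seven-membered rings; closure of a medium ring in which the transposed alkene becomes endocyclic has not been shown. The ten-membered ring closes in a 10-endo mode with respect to the allyl unit, through a bicyclic transition state in which the B–O–C2–C3–C4–C5 chair is bridged by C6–C10 and C1. C2 is set by chirality transfer from C5: (5R) with C6 pseudo-axial and the enal residue pseudo-equatorial should give (2S). The pseudo-axial position of C6 is enforced by allylic 1,2-strain with the C15 methyl group and by the ring, which tolerates only a cis C4=C5 bond, so alkene geometry and C2 configuration are coupled. The step needs ring closure to outrun bimolecular allylboration and β-elimination of boron with the lactone oxygen; high dilution, neutral conditions, the cis C1=C10 bond and the trans-lactone that holds C5 and C2 within reach are meant to secure this.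

Step 15
Reactants: 29 (2S,6R,7R,8R)-8-angeloyloxy-14-[(tert-butyldiphenylsilyl)oxy]-2-hydroxygermacra-1(10)E,4Z,11(13)-trien-6,12-olide
Product: 30 (2S,6R,7R,8R)-8-angeloyloxy-2,14-dihydroxygermacra-1(10)E,4Z,11(13)-trien-6,12-olide
Conditions: HF·pyridine, pyridine, THF, 0 °C to rt
Reagents that add atoms: none
Why: Desilylation with buffered HF·pyridine should free the C14 hydroxyl without touching the esters, the α-methylene lactone or the allylic C2 alcohol.

Step 16
Reactants: 30 (2S,6R,7R,8R)-8-angeloyloxy-2,14-dihydroxygermacra-1(10)E,4Z,11(13)-trien-6,12-olide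
Product: 31 (2S,6R,7R,8R)-14-acetoxy-8-angeloyloxy-2-hydroxygermacra-1(10)E,4Z,11(13)-trien-6,12-olide (CNP0151426.1)
Conditions: AcCl, 2,4,6-collidine, CH2Cl2, −78 °C
Reagents that add atoms: acetyl chloride, CC(Cl)=O
Why: Acetylation under kinetic control at low temperature should select the primary allylic C14 hydroxyl over the secondary, ring-bound C2 hydroxyl and give the target.

**Compound list**

1 | but-2-yne-1,4-diol | OCC#CCO | starting material
2 | 4-[(tert-butyldiphenylsilyl)oxy]but-2-yn-1-ol | OCC#CCO[Si](c1ccccc1)(c1ccccc1)C(C)(C)C | intermediate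
3 | sodium cyclic alkenylalanate (2,5-dihydro-1,2-oxaalumol-2-uide with two 2-methoxyethoxy groups on aluminium; C10–Al, C2–O–Al) | [Na+].COCCO[Al-]1(OCCOC)OCC=C1CO[Si](c2ccccc2)(c2ccccc2)C(C)(C)C | intermediate
4 | (Z)-4-[(tert-butyldiphenylsilyl)oxy]-3-iodobut-2-en-1-ol | OC/C=C(\I)CO[Si](c1ccccc1)(c1ccccc1)C(C)(C)C | intermediate
5 | (Z)-tert-butyl{[2-iodo-4-(triethylsilyloxy)but-2-en-1-yl]oxy}diphenylsilane | CC[Si](CC)(CC)OC/C=C(\I)CO[Si](c1ccccc1)(c1ccccc1)C(C)(C)C | intermediate
6 | oxirane | C1CO1 | starting material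
7 | {(Z)-1-[(tert-butyldiphenylsilyl)oxy]-4-[(triethylsilyl)oxy]but-2-en-2-yl}magnesium chloride | CC[Si](CC)(CC)OC/C=C(\[Mg]Cl)CO[Si](c1ccccc1)(c1ccccc1)C(C)(C)C | intermediate
8 | (E)-3-{[(tert-butyldiphenylsilyl)oxy]methyl}-5-[(triethylsilyl)oxy]pent-3-en-1-ol | OCC/C(CO[Si](c1ccccc1)(c1ccccc1)C(C)(C)C)=C\CO[Si](CC)(CC)CC | intermediate
9 | (E)-3-{[(tert-butyldiphenylsilyl)oxy]methyl}-5-[(triethylsilyl)oxy]pent-3-enal | O=CC/C(CO[Si](c1ccccc1)(c1ccccc1)C(C)(C)C)=C\CO[Si](CC)(CC)CC | intermediate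
10 | (R)-2,2-dimethyl-1,3-dioxolane-4-carbaldehyde | CC1(C)OC[C@@H](O1)C=O | starting material
11 | methyl acrylate | C=CC(=O)OC | starting material
12 | methyl 2-{[(4R)-2,2-dimethyl-1,3-dioxolan-4-yl](hydroxy)methyl}prop-2-enoate (both carbinol epimers) | CC1(C)OC[C@@H](O1)C(O)C(=C)C(=O)OC | intermediate
13 | methyl (Z)-2-(bromomethyl)-3-[(4S)-2,2-dimethyl-1,3-dioxolan-4-yl]prop-2-enoate | CC1(C)OC[C@@H](O1)/C=C(\CBr)C(=O)OC | intermediate
14 | dibromo{(Z)-3-[(4S)-2,2-dimethyl-1,3-dioxolan-4-yl]-2-(methoxycarbonyl)prop-2-en-1-yl}indium (one component of the allylindium reagent) | CC1(C)OC[C@@H](O1)/C=C(\C[In](Br)Br)C(=O)OC | intermediate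
15 | methyl (3R,4R,6E)-6-{[(tert-butyldiphenylsilyl)oxy]methyl}-3-[(4S)-2,2-dimethyl-1,3-dioxolan-4-yl]-4-hydroxy-2-methylidene-8-[(triethylsilyl)oxy]oct-6-enoate (7R,8R in germacrane numbering) | CC1(C)OC[C@@H](O1)[C@H](C(=C)C(=O)OC)[C@H](O)C/C(CO[Si](c2ccccc2)(c2ccccc2)C(C)(C)C)=C\CO[Si](CC)(CC)CC | intermediate
16 | angelic acid, (Z)-2-methylbut-2-enoic acid | C/C=C(/C)C(=O)O | starting material
17 | (Z)-2-methylbut-2-enoic 2,4,6-trichlorobenzoic anhydride | C/C=C(/C)C(=O)OC(=O)c1c(Cl)cc(Cl)cc1Cl | intermediate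
18 | methyl (3R,4R,6E)-6-{[(tert-butyldiphenylsilyl)oxy]methyl}-3-[(4S)-2,2-dimethyl-1,3-dioxolan-4-yl]-2-methylidene-4-{[(2Z)-2-methylbut-2-enoyl]oxy}-8-[(triethylsilyl)oxy]oct-6-enoate | CC1(C)OC[C@@H](O1)[C@H](C(=C)C(=O)OC)[C@H](OC(=O)/C(C)=C\C)C/C(CO[Si](c2ccccc2)(c2ccccc2)C(C)(C)C)=C\CO[Si](CC)(CC)CC | intermediate
19 | methyl (3R,4R,6E)-6-{[(tert-butyldiphenylsilyl)oxy]methyl}-3-formyl-8-hydroxy-2-methylidene-4-{[(2Z)-2-methylbut-2-enoyl]oxy}oct-6-enoate (C6 aldehyde, 7R,8R) | O=C[C@H](C(=C)C(=O)OC)[C@H](OC(=O)/C(C)=C\C)C/C(CO[Si](c1ccccc1)(c1ccccc1)C(C)(C)C)=C\CO | intermediate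
20 | prop-2-yn-1-ol | C#CCO | starting material
21 | dimethyl{(E)-3-[(dimethylalumanyl)oxy]-2-methylprop-1-en-1-yl}alumane | C[Al](C)/C=C(\C)CO[Al](C)C | intermediate
22 | (E)-2-methyl-3-(4,4,5,5-tetramethyl-1,3,2-dioxaborolan-2-yl)prop-2-en-1-ol | OC/C(C)=C/B1OC(C)(C)C(C)(C)O1 | intermediate
23 | 2,2'-[(1E)-2-methylprop-1-ene-1,3-diyl]bis(4,4,5,5-tetramethyl-1,3,2-dioxaborolane) | CC1(C)OB(OC1(C)C)C/C(C)=C/B1OC(C)(C)C(C)(C)O1 | intermediate
24 | methyl (3S,4R,6E)-6-{[(tert-butyldiphenylsilyl)oxy]methyl}-8-hydroxy-2-methylidene-4-{[(2Z)-2-methylbut-2-enoyl]oxy}-3-{(1R,2R)-3-methyl-2-(pinacolboryl)-1-[(pinacolboryl)oxy]but-3-en-1-yl}oct-6-enoate (5R,6R,7S,8R) | C=C(C(=O)OC)[C@@H]([C@H](OB1OC(C)(C)C(C)(C)O1)[C@H](B1OC(C)(C)C(C)(C)O1)C(C)=C)[C@H](OC(=O)/C(C)=C\C)C/C(CO[Si](c1ccccc1)(c1ccccc1)C(C)(C)C)=C\CO | intermediate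
25 | methyl (3S,4R,6E)-6-{[(tert-butyldiphenylsilyl)oxy]methyl}-8-hydroxy-3-[(1R,2R)-1-hydroxy-3-methyl-2-(pinacolboryl)but-3-en-1-yl]-2-methylidene-4-{[(2Z)-2-methylbut-2-enoyl]oxy}oct-6-enoate (5R,6R,7S,8R) | C=C(C(=O)OC)[C@@H]([C@H](O)[C@H](B1OC(C)(C)C(C)(C)O1)C(C)=C)[C@H](OC(=O)/C(C)=C\C)C/C(CO[Si](c1ccccc1)(c1ccccc1)C(C)(C)C)=C\CO | intermediate
26 | (1R,3E)-3-{[(tert-butyldiphenylsilyl)oxy]methyl}-5-hydroxy-1-{(2R,3R)-4-methylidene-2-[(1R)-2-methyl-1-(4,4,5,5-tetramethyl-1,3,2-dioxaborolan-2-yl)prop-2-en-1-yl]-5-oxooxolan-3-yl}pent-3-en-1-yl (2Z)-2-methylbut-2-enoate (5R,6R,7R,8R) | C=C1C(=O)O[C@H]([C@H](B2OC(C)(C)C(C)(C)O2)C(C)=C)[C@H]1[C@H](OC(=O)/C(C)=C\C)C/C(CO[Si](c2ccccc2)(c2ccccc2)C(C)(C)C)=C\CO | intermediate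
27 | the C2 enal of 26: (1R,3E)-3-{[(tert-butyldiphenylsilyl)oxy]methyl}-1-{(2R,3R)-4-methylidene-2-[(1R)-2-methyl-1-(pinacolboryl)prop-2-en-1-yl]-5-oxooxolan-3-yl}-5-oxopent-3-en-1-yl (2Z)-2-methylbut-2-enoate | C=C1C(=O)O[C@H]([C@H](B2OC(C)(C)C(C)(C)O2)C(C)=C)[C@H]1[C@H](OC(=O)/C(C)=C\C)C/C(CO[Si](c2ccccc2)(c2ccccc2)C(C)(C)C)=C\C=O | intermediate
28 | 2-O-pinacolboryl ester of 29 | C=C1C(=O)O[C@@H]2/C=C(/C)C[C@H](OB3OC(C)(C)C(C)(C)O3)/C=C(/CO[Si](c3ccccc3)(c3ccccc3)C(C)(C)C)C[C@@H](OC(=O)/C(C)=C\C)[C@@H]12 | intermediate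
29 | (2S,6R,7R,8R)-8-angeloyloxy-14-[(tert-butyldiphenylsilyl)oxy]-2-hydroxygermacra-1(10)E,4Z,11(13)-trien-6,12-olide | C=C1C(=O)O[C@@H]2/C=C(/C)C[C@H](O)/C=C(/CO[Si](c3ccccc3)(c3ccccc3)C(C)(C)C)C[C@@H](OC(=O)/C(C)=C\C)[C@@H]12 | intermediate
30 | (2S,6R,7R,8R)-8-angeloyloxy-2,14-dihydroxygermacra-1(10)E,4Z,11(13)-trien-6,12-olide | C=C1C(=O)O[C@@H]2/C=C(/C)C[C@H](O)/C=C(/CO)C[C@@H](OC(=O)/C(C)=C\C)[C@@H]12 | intermediate
31 | (2S,6R,7R,8R)-14-acetoxy-8-angeloyloxy-2-hydroxygermacra-1(10)E,4Z,11(13)-trien-6,12-olide (CNP0151426.1) | C=C1C(=O)O[C@@H]2/C=C(/C)C[C@H](O)/C=C(/COC(C)=O)C[C@@H](OC(=O)/C(C)=C\C)[C@@H]12 | target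

**Step count.** Total: 16 steps. Longest linear sequence: 12 steps (1, 2, 3, 4, 5, 8, 9, 10, 13, 14, 15, 16).

**Steps most likely to fail, with fallbacks**

Step 14 (Proposed new method). What may go wrong: the medium-ring transition state may adopt a boat-like or aldehyde-axial arrangement, so that chirality transfer from C5 is eroded or inverted and the C2 epimer forms; bimolecular allylboration is a second threat, which dilution is meant to answer. The fallback uses known chemistry and sets out from 26. Its cyclisation product would then be the C2 epimer of 29, (2R,6R,7R,8R)-8-angeloyloxy-14-[(tert-butyldiphenylsilyl)oxy]-2-hydroxygermacra-1(10)E,4Z,11(13)-trien-6,12-olide F1. Oxidation of the allylic alcohol with MnO2 (CH2Cl2, rt) should give the dienone (6R,7R,8R)-8-angeloyloxy-14-[(tert-butyldiphenylsilyl)oxy]-2-oxogermacra-1(10)E,4Z,11(13)-trien-6,12-olide F2. Reagent-controlled 1,2-reduction with (R)-2-methyl-CBS-oxazaborolidine and catecholborane (toluene, −78 °C) should then deliver hydride so as to give the (2S) alcohol, and the fallback comes back to the route at 29. C2 is thus set by reduction instead of by allyl transfer.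

Step 13. What may go wrong: aldehyde 19 is α-branched, β-acyloxylated and doubly activated at C7, so epimerisation at C7 or β-elimination of the angelate may outrun the slow acid-catalysed addition of the electron-poor γ-boryl allylboronate. The fallback replaces the allylboron nucleophile by a faster allylindium and sets out from 22 and 19. Alcohol 22 is converted (CBr4, PPh3, CH2Cl2, 0 °C) into 2-[(1E)-3-bromo-2-methylprop-1-en-1-yl]-4,4,5,5-tetramethyl-1,3,2-dioxaborolane F3. Indium-mediated Barbier reaction of F3 with 19 (In powder, THF/H2O, rt) should give hydroxy ester 25 through the same chair arrangement (anti C5/C6), now under Felkin–Anh control alone. Lactonisation on silica brings the fallback back to the route at 26.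

Step 8. What may go wrong: facial discrimination at C7 by the dioxolane may be poor in the loose, aqueous indium transition state, and E/Z equilibration of the allylindium may erode the syn C7/C8 relationship. The fallback uses an allylboron reagent with a tight, Lewis-acid-organised chair and sets out from 12. Acetylation (Ac2O, DMAP, CH2Cl2) gives methyl 2-{acetoxy[(4R)-2,2-dimethyl-1,3-dioxolan-4-yl]methyl}prop-2-enoate F4. Copper-catalysed SN2′ borylation (B2pin2, CuCl, KOAc, DMF) should give methyl (E)-3-[(4S)-2,2-dimethyl-1,3-dioxolan-4-yl]-2-[(4,4,5,5-tetramethyl-1,3,2-dioxaborolan-2-yl)methyl]prop-2-enoate F5, with the dioxolane cis to the borylmethyl group. Allylboration of aldehyde 9 with F5 catalysed by Sc(OTf)3 (toluene, −78 °C) is stereospecific and should give the syn adduct, and the fallback comes back to the route at 15.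

**Further compounds**

F1 | step 14 | (2R,6R,7R,8R)-8-angeloyloxy-14-[(tert-butyldiphenylsilyl)oxy]-2-hydroxygermacra-1(10)E,4Z,11(13)-trien-6,12-olide | C=C1C(=O)O[C@@H]2/C=C(/C)C[C@@H](O)/C=C(/CO[Si](c3ccccc3)(c3ccccc3)C(C)(C)C)C[C@@H](OC(=O)/C(C)=C\C)[C@@H]12
F2 | step 14 | (6R,7R,8R)-8-angeloyloxy-14-[(tert-butyldiphenylsilyl)oxy]-2-oxogermacra-1(10)E,4Z,11(13)-trien-6,12-olide | C=C1C(=O)O[C@@H]2/C=C(/C)CC(=O)/C=C(/CO[Si](c3ccccc3)(c3ccccc3)C(C)(C)C)C[C@@H](OC(=O)/C(C)=C\C)[C@@H]12
F3 | step 13 | 2-[(1E)-3-bromo-2-methylprop-1-en-1-yl]-4,4,5,5-tetramethyl-1,3,2-dioxaborolane | BrC/C(C)=C/B1OC(C)(C)C(C)(C)O1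
F4 | step 8 | methyl 2-{acetoxy[(4R)-2,2-dimethyl-1,3-dioxolan-4-yl]methyl}prop-2-enoate | CC1(C)OC[C@@H](O1)C(OC(C)=O)C(=C)C(=O)OC
F5 | step 8 | methyl (E)-3-[(4S)-2,2-dimethyl-1,3-dioxolan-4-yl]-2-[(4,4,5,5-tetramethyl-1,3,2-dioxaborolan-2-yl)methyl]prop-2-enoate | CC1(C)OC[C@@H](O1)/C=C(\CB2OC(C)(C)C(C)(C)O2)C(=O)OC
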